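**Retrosynthetic overview**
1. End game, no ring changes: 1-oxo-10-acetate ⇐ E-1(10)-alkene (ketohydroxylation, acetylation). 8α-methacrylate ⇐ 8-ketone (CBS reduction, acylation). 7(11)-ene-13-acetate ⇐ 11(13)-methylene lactone (nucleophilic epoxidation, E1cB opening, acetylation).
2. Key disconnection: C6–C7, the bond closed when a farnesyl chain folds to a germacrane, and O6–C12, the costunolide-type lactonisation. Both are made in one flask from an open-chain 8-oxo "farnesoid" keto aldehyde ester by a dienolate macro-aldol/lactonisation.
3. Open chain ⇐ C10 allylic chloride + CO (becomes C8) + C4 allylstannane (C7, C11, C12, C13) by a three-component carbonylative Stille coupling.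
4. C10 piece ⇐ an acyclic monoterpene allylic alcohol by Sharpless epoxidation (sets C4 and C5), ene-type chlorination and oxidation. C6 and C10 follow by relay, C8 by catalyst control.
5. Ring order: oxirane (on the open chain, as stereochemical anchor) → ten-membered carbocycle → γ-lactone (same operation as the carbocycle).

Assumption: locants C1–C15 are the germacrane numbering of the target and are used for all intermediates, open-chain ones included. C6 is the lactone carbinol, C8 the methacrylate carbinol, C10 the tertiary acetate carbon, C12 the lactone C=O and C13 the CH2OAc carbon.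

**Step 1**
Reactants: 1 geraniol
Product: 2 (2R,3R)-2,3-epoxygeraniol
Conditions: Ti(OiPr)4 (5 mol %), D-(−)-diethyl tartrate (6 mol %), t-BuOOH, 4 Å MS, CH2Cl2, −20 °C
Reagents that add atoms: tert-butyl hydroperoxide, CC(C)(C)OO
Why: Sharpless asymmetric epoxidation, in which the titanium tartrate complex binds the allylic alcohol so that only the 2,3-alkene reacts, and D-(−)-diethyl tartrate gives the (2R,3R)-oxirane (future C5 and C4, about 95 % ee).

**Step 2**
Reactants: 2 (2R,3R)-2,3-epoxygeraniol
Product: 3 [(2R,3R)-3-(3-chloro-4-methylpent-4-en-1-yl)-3-methyloxiran-2-yl]methanol (both C–Cl epimers)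
Conditions: NCS, PhSeCl (5 mol %), CH2Cl2, 23 °C
Reagents that add atoms: N-chlorosuccinimide, O=C1CCC(=O)N1Cl
Why: Selenium-catalysed ene-type allylic chlorination of the only remaining alkene gives the transposed secondary allylic chloride next to a 1,1-disubstituted alkene, and the unselectively formed C–Cl centre is erased in step 5.

**Step 3**
Reactants: 3 chloro epoxy alcohol
Product: 4 (2S,3R)-3-(3-chloro-4-methylpent-4-en-1-yl)-3-methyloxirane-2-carbaldehyde (both C–Cl epimers)
Conditions: TEMPO (10 mol %), PhI(OAc)2, CH2Cl2, 0 → 23 °C
Reagents that add atoms: none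
Why: The TEMPO/PhI(OAc)2 oxoammonium oxidation stops at the aldehyde under nearly neutral conditions that spare oxirane, allylic chloride and alkene, and no stereocentre is touched (the oxirane CH changes descriptor from R to S only through CIP priorities).

**Step 4**
Reactants: 5 methyl 2-(bromomethyl)acrylate
Product: 6 methyl 2-[(tributylstannyl)methyl]acrylate
Conditions: Zn dust, Bu3SnCl, THF/sat. aq NH4Cl, 23 °C
Reagents that add atoms: tributyltin chloride, CCCC[Sn](Cl)(CCCC)CCCC
Why: Barbier-type zinc insertion into the activated allylic bromide and trapping with Bu3SnCl gives the allylstannane, and allylic transposition is degenerate because both allyl termini are CH2.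

**Step 5**
Reactants: 4 chloro epoxy aldehyde, 6 methyl 2-[(tributylstannyl)methyl]acrylate
Product: 7 methyl (6E)-9-[(2R,3S)-3-formyl-2-methyloxiran-2-yl]-6-methyl-2-methylidene-4-oxonon-6-enoate (open-chain 8-oxo precursor)
Conditions: Pd2(dba)3 (2.5 mol %), AsPh3 (10 mol %), CO (3 atm), THF, 45 °C
Reagents that add atoms: carbon monoxide, [C-]#[O+]
Why: In this three-component carbonylative Stille coupling (allyl chloride + CO + allylstannane → diallyl ketone), zerovalent palladium ionises only the allylic chloride, both epimers converge on the syn-π-allyl complex, CO inserts at the unsubstituted terminus so the new trisubstituted alkene is E, and the acylpalladium is intercepted by 6 under neutral conditions that spare the epoxy aldehyde.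

**Step 6** (key step)
Reactants: 7 open-chain 8-oxo precursor
Product: 10 8-oxoparthenolide [(4R,5R,6S,7S)-4,5-epoxy-8-oxogermacra-1(10)E,11(13)-dien-12,6-olide], via lithium dienolate 8 (not isolated), via lithium aldolate 9 (not isolated)
Conditions: LiN(SiMe3)2 (1.05 equiv, syringe pump), THF (1 mM), −78 → −30 °C; AcOH, −78 °C
Reagents that add atoms: none
Why: Proposed new method: slow addition of the hindered amide base to the very dilute keto aldehyde removes the most acidic proton (C7–H, flanked by the ketone and the ester-bearing vinyl group, while any C9 enolate re-equilibrates through unreacted ketone and could only close a prohibitively strained eight-membered E-cycloalkene), dienolate 8 attacks the only and non-enolisable aldehyde through its α-carbon in a lithium-bridged six-membered transition state pre-folded by the E-alkene and the trans-oxirane, C7 approaches anti to the oxirane C5–O bond with the carbonyl oxygen on the ring periphery so that C6 is formed S, and alkoxide 9 is drained irreversibly by five-exo lactonisation onto C12 (C7 is set trans but is erased in step 7), the closest known reaction types being amide-base macroaldolisations and the aldol–lactonisation half of the Stobbe condensation.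

**Step 7**
Reactants: 10 8-oxoparthenolide
Product: 13 13-acetoxy-4α,5β-epoxy-8-oxogermacra-1(10)E,7(11)-dien-12,6α-olide, via spiro-oxirane 11 (not isolated), via lithium 13-alkoxide 12 (not isolated)
Conditions: t-BuOOH, n-BuLi, THF, −78 → −20 °C; Ac2O, −20 → 0 °C
Reagents that add atoms: tert-butyl hydroperoxide, CC(C)(C)OO; acetic anhydride, CC(=O)OC(C)=O
Why: Proposed new method: t-BuOOLi is far too weak a base to enolise the ketone but adds readily to the exocyclic methylene lactone (Weitz–Scheffer epoxidation) to give 11, the t-BuOLi released then removes C7–H so that the β,γ-epoxy ketone opens by E1cB to the conjugated 7(11)-ene alkoxide 12 (C9 deprotonation is reversible and unproductive), and Ac2O traps 12 before it can close onto the C8 ketone, the closest known reaction types being nucleophilic epoxidation of α-methylene lactones and base-induced β,γ-epoxy ketone to γ-hydroxy enone isomerisation, with C7 the only stereocentre affected and deliberately destroyed.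

**Step 8**
Reactants: 13 13-acetoxy 8-ketone
Product: 14 13-acetoxy-4α,5β-epoxy-8α-hydroxygermacra-1(10)E,7(11)-dien-12,6α-olide (8S)
Conditions: (R)-2-methyl-CBS-oxazaborolidine (0.5 equiv), BH3·SMe2, CH2Cl2/toluene, −40 °C; MeOH
Reagents that add atoms: none
Why: In this Corey–Bakshi–Shibata reduction the (R)-catalyst treats the fully substituted alkenyl carbon C7 as the large group and the C9 methylene as the small one, so hydride is delivered to the face that gives the (8S)-(8α)-alcohol, in the 1,2-sense only, leaving lactone, acetate, oxirane and the trisubstituted alkene untouched at −40 °C.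

**Step 9**
Reactants: 14 8α-alcohol
Product: 15 13-acetoxy-4α,5β-epoxy-8α-methacryloyloxygermacra-1(10)E,7(11)-dien-12,6α-olide
Conditions: methacrylic anhydride, Et3N, DMAP (10 mol %), CH2Cl2, 0 °C
Reagents that add atoms: methacrylic anhydride, C=C(C)C(=O)OC(=O)C(C)=C
Why: DMAP-catalysed (Steglich-type) acylation of the only free hydroxyl proceeds at oxygen with retention at C8, and at 0 °C it is too mild to deprotonate the butenolide C6–H next to the oxirane.

**Step 10**
Reactants: 15 8α-methacrylate
Product: 16 10-O-deacetylglaucolide A (10α-hydroxy-1-oxo compound, 10R)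
Conditions: RuCl3 (2 mol %), KHSO5 (as 2KHSO5·KHSO4·K2SO4), NaHCO3, EtOAc/MeCN/H2O, 23 °C, short contact time
Reagents that add atoms: potassium peroxymonosulfate, [K+].[O-]S(=O)(=O)OO
Why: In this RuO4-catalysed ketohydroxylation (Plietker conditions) the [3+2] addition to the only electron-rich alkene takes place on the exposed outer face of the E-1(10)-alkene in the crown conformer with C14 on the β-face, the face peracids attack in parthenolide-type germacranolides, so oxygen at C10 is α (10R) and the secondary C1–O is oxidised on to the ketone, while the methacrylate and butenolide alkenes are electron-poor and react much more slowly.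

**Step 11**
Reactants: 16 10-O-deacetylglaucolide A
Product: 17 glaucolide A
Conditions: Ac2O, DMAP (2 equiv), CH2Cl2, 23 °C
Reagents that add atoms: acetic anhydride, CC(=O)OC(C)=O
Why: DMAP-mediated acetylation of the tertiary α-ketol takes place at oxygen with retention at C10, and the mild non-acidic medium spares the oxirane, the allylic acetate and the base-labile C6–H.

**Compound list**
1 | geraniol, (2E)-3,7-dimethylocta-2,6-dien-1-ol | CC(C)=CCC/C(C)=C/CO | starting material
2 | (2R,3R)-2,3-epoxygeraniol | CC(C)=CCC[C@@]1(C)O[C@@H]1CO | intermediate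
3 | [(2R,3R)-3-(3-chloro-4-methylpent-4-en-1-yl)-3-methyloxiran-2-yl]methanol, both C–Cl epimers | C=C(C)C(Cl)CC[C@@]1(C)O[C@@H]1CO | intermediate
4 | (2S,3R)-3-(3-chloro-4-methylpent-4-en-1-yl)-3-methyloxirane-2-carbaldehyde, both C–Cl epimers | C=C(C)C(Cl)CC[C@@]1(C)O[C@@H]1C=O | intermediate
5 | methyl 2-(bromomethyl)acrylate | C=C(CBr)C(=O)OC | starting material
6 | methyl 2-[(tributylstannyl)methyl]acrylate | C=C(C[Sn](CCCC)(CCCC)CCCC)C(=O)OC | intermediate
7 | methyl (6E)-9-[(2R,3S)-3-formyl-2-methyloxiran-2-yl]-6-methyl-2-methylidene-4-oxonon-6-enoate | COC(=O)C(=C)CC(=O)C/C(C)=C/CC[C@@]1(C)O[C@@H]1C=O | intermediate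
8 | lithium C7=C8 dienolate of 7 (enolate geometry not defined) | COC(=O)C(=C)C=C([O-])C/C(C)=C/CC[C@@]1(C)O[C@@H]1C=O.[Li+] | intermediate
9 | lithium 6-alkoxide of methyl (4R,5R,6S,7S)-4,5-epoxy-6-hydroxy-8-oxogermacra-1(10)E,11(13)-dien-12-oate | COC(=O)C(=C)[C@@H]1C(=O)C/C(C)=C/CC[C@@]2(C)O[C@@H]2[C@H]1[O-].[Li+] | intermediate
10 | 8-oxoparthenolide, (4R,5R,6S,7S)-4,5-epoxy-8-oxogermacra-1(10)E,11(13)-dien-12,6-olide | O=C1C/C(C)=C/CC[C@@]2(C)O[C@@H]2[C@H]2OC(=O)C(=C)[C@H]12 | intermediate
11 | 11,13-epoxide of 10 (spiro-oxirane, C11 configuration not defined) | O=C1C/C(C)=C/CC[C@@]2(C)O[C@@H]2[C@H]2OC(=O)C3(CO3)[C@H]12 | intermediate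
12 | lithium 13-alkoxide of 4α,5β-epoxy-13-hydroxy-8-oxogermacra-1(10)E,7(11)-dien-12,6α-olide | O=C1C/C(C)=C/CC[C@@]2(C)O[C@@H]2[C@H]2OC(=O)C(C[O-])=C12.[Li+] | intermediate
13 | 13-acetoxy-4α,5β-epoxy-8-oxogermacra-1(10)E,7(11)-dien-12,6α-olide | O=C1C/C(C)=C/CC[C@@]2(C)O[C@@H]2[C@H]2OC(=O)C(COC(C)=O)=C12 | intermediate
14 | 13-acetoxy-4α,5β-epoxy-8α-hydroxygermacra-1(10)E,7(11)-dien-12,6α-olide (8S) | O[C@H]1C/C(C)=C/CC[C@@]2(C)O[C@@H]2[C@H]2OC(=O)C(COC(C)=O)=C12 | intermediate
15 | 13-acetoxy-4α,5β-epoxy-8α-methacryloyloxygermacra-1(10)E,7(11)-dien-12,6α-olide | C=C(C)C(=O)O[C@H]1C/C(C)=C/CC[C@@]2(C)O[C@@H]2[C@H]2OC(=O)C(COC(C)=O)=C12 | intermediate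
16 | 10-O-deacetylglaucolide A (10α-hydroxy, 1-oxo) | C=C(C)C(=O)O[C@H]1C[C@@](C)(O)C(=O)CC[C@@]2(C)O[C@@H]2[C@H]2OC(=O)C(COC(C)=O)=C12 | intermediate
17 | glaucolide A (4R,5R,6S,8S,10R) | C=C(C)C(=O)O[C@H]1C[C@@](C)(OC(C)=O)C(=O)CC[C@@]2(C)O[C@@H]2[C@H]2OC(=O)C(COC(C)=O)=C12 | target

**Step count**
- Total steps: 11.
- Longest linear sequence: 10 (steps 1–3 and 5–11).

**The three steps most likely to fail**

Step 6 (macro-aldol/lactonisation). The risks are:
- competing C9 enolisation with drift of the 1(10)-alkene into conjugation;
- oligomerisation;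
- γ-attack through C13;
- Stobbe-type opening of the lactone by the methoxide that is released.

The fallback sets out from 7 and comes back at 10. It replaces Brønsted-base enolisation by a regiodefined organochromium closure of the same bond. Compound 7 is silylated under equilibrating conditions (Me3SiOTf, Et3N, CH2Cl2, −78 → 0 °C; the epoxy aldehyde cannot enolise) to the conjugated trimethylsilyl dienol ether F1. NBS in THF at −78 °C converts this into the 13-bromo enone F2. CrCl2 in THF at high dilution (divalent chromium is oxidised to trivalent chromium) then turns the allylic bromide into an allylchromium/chromium dienolate. This adds to the aldehyde through C7 in Nozaki–Hiyama fashion under neutral conditions, and the chromium alkoxide lactonises to 10.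

Step 7 (epoxidation/E1cB/acetylation). The risks are:
- prototropic shift of 10 to the 13-methyl butenolide before peroxide addition;
- closure of alkoxide 12 onto the C8 ketone, followed by furan formation;
- over-epoxidation of the product.

The fallback sets out from 10 and comes back at 13. It reverses the polarity at C13, using electrophilic halogenation instead of a nucleophilic oxidant. Compound 10 is converted with Me3SiOTf/Et3N into the cross-conjugated silyl dienol ether F3. NBS at −78 °C gives the 13-bromo butenolide F4; any 7-bromo isomer converges in the next operation by SN2′ attack. AgOAc in CH2Cl2 then displaces bromide to give 13 without a free 13-hydroxyl ever being present.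

Step 10 (ketohydroxylation). The risks are C=C cleavage, attack on the electron-poor alkenes and insufficient face selectivity.

The fallback sets out from 15 and comes back at 16. It separates the C–O bond-forming event from the oxidation-state adjustment. Osmylation (OsO4 2 mol %, N-methylmorpholine N-oxide, acetone/H2O, 0 °C) gives the 1β,10α-diol F5, whose configuration can be checked and, if necessary, steered with a cinchona ligand. Selective oxidation of the secondary C1 hydroxyl (Dess–Martin periodinane, CH2Cl2, 0 °C) then gives 16.

**Further compounds**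
F1 | step 6 | trimethylsilyl C7=C8 dienol ether of 7 (enol ether geometry not defined) | COC(=O)C(=C)C=C(O[Si](C)(C)C)C/C(C)=C/CC[C@@]1(C)O[C@@H]1C=O
F2 | step 6 | methyl (6E)-2-(bromomethyl)-9-[(2R,3S)-3-formyl-2-methyloxiran-2-yl]-6-methyl-4-oxonona-2,6-dienoate (2-ene geometry not defined) | COC(=O)C(CBr)=CC(=O)C/C(C)=C/CC[C@@]1(C)O[C@@H]1C=O
F3 | step 7 | 8-trimethylsilyloxy-4α,5β-epoxygermacra-1(10)E,7,11(13)-trien-12,6α-olide (7-ene geometry not defined) | C[Si](C)(C)OC=1C/C(C)=C/CC[C@@]2(C)O[C@@H]2[C@H]2OC(=O)C(=C)C=12
F4 | step 7 | 13-bromo-4α,5β-epoxy-8-oxogermacra-1(10)E,7(11)-dien-12,6α-olide | O=C1C/C(C)=C/CC[C@@]2(C)O[C@@H]2[C@H]2OC(=O)C(CBr)=C12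
F5 | step 10 | 13-acetoxy-4α,5β-epoxy-1β,10α-dihydroxy-8α-methacryloyloxygermacr-7(11)-en-12,6α-olide | C=C(C)C(=O)O[C@H]1C[C@@](C)(O)[C@H](O)CC[C@@]2(C)O[C@@H]2[C@H]2OC(=O)C(COC(C)=O)=C12
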